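**Retrosynthetic overview**
1. Target 11 ⇒ phenol 10: the C4–OMe bond is made last by oxidative methoxylation (dearomatisation), which creates the C4 centre.
2. 10 ⇒ aryl bromide 6 + (R)-sec-alkyl boronic ester 2: key C4–C8 bond. O-activation of a phenoxide–boronate complex turns the phenol para carbon into an acceptor (phenoxenium, a vinylogous enolonium equivalent), and the sec-alkyl group shifts from boron to C4 with retention.
3. 2 ⇒ (E)-methylisoeugenol 1 (Cu-catalysed enantioselective protoboration sets C8); 6 ⇒ 4-bromo-3-methoxyphenol 3 (O-allylation, Claisen).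
4. Ring order: no ring is built. Both benzene rings are bought; the dienone ring is the phenol ring of 10, dearomatised in the last step.

Assumption: atom labels follow the dienone (C1 = C=O, C2 = allyl carbon, C4 = quaternary C–OMe, C5 = enol-ether C–OMe; C8 = side-chain CH(CH3) on C4, C7 = benzylic CH2). The target is (4R,8R). The ligand antipode in step 1 is the one that gives (R)-2.

**Step 1**
Reactants: 1 (E)-methylisoeugenol (1,2-dimethoxy-4-[(E)-prop-1-enyl]benzene)
Product: 2 (R)-2-[1-(3,4-dimethoxyphenyl)propan-2-yl]-4,4,5,5-tetramethyl-1,3,2-dioxaborolane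
Conditions: B2pin2 (1.1 equiv), CuCl (5 mol %), chiral sulfonate-bridged imidazolinium salt (NHC precursor, 5 mol %), KOt-Bu (20 mol %), MeOH (2 equiv), THF, −50 °C
Reagents that add atoms: bis(pinacolato)diboron, CC1(C)OB(OC1(C)C)B1OC(C)(C)C(C)(C)O1
Why: Copper-catalysed enantioselective protoboration: the NHC–Cu–Bpin species adds syn across the aryl alkene with boron at C8 and copper at benzylic C7, MeOH protonates the C–Cu bond, and the chiral NHC selects the alkene face, setting C8 as R.

**Step 2**
Reactants: 3 4-bromo-3-methoxyphenol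
Product: 4 4-(allyloxy)-1-bromo-2-methoxybenzene
Conditions: allyl bromide, K2CO3, acetone, reflux
Reagents that add atoms: allyl bromide, C=CCBr
Why: Williamson ether synthesis; the phenoxide is O-alkylated cleanly in a polar solvent.

**Step 3**
Reactants: 4 4-(allyloxy)-1-bromo-2-methoxybenzene
Product: 6 2-allyl-4-bromo-5-methoxyphenol, via Claisen dienone 5 (not isolated)
Conditions: PhNEt2, 195 °C
Reagents that add atoms: none
Why: Aromatic Claisen rearrangement; the [3,3] shift goes to the free ortho carbon para to OMe because the other ortho carbon is blocked by the methoxy group (pushed toward it by the neighbouring bromine), and dienone 5 tautomerises to the phenol.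

**Step 4**
Reactants: 6 2-allyl-4-bromo-5-methoxyphenol; 2 (R)-2-[1-(3,4-dimethoxyphenyl)propan-2-yl]-4,4,5,5-tetramethyl-1,3,2-dioxaborolane
Product: 10 2-allyl-4-[(2R)-1-(3,4-dimethoxyphenyl)propan-2-yl]-5-methoxyphenol, via aryllithium 7 (not isolated), via boronate complex 8 (not isolated), via boryl dienone 9 (not isolated)
Conditions: 6 (1.3 equiv), n-BuLi (1 equiv per 6) then t-BuLi (2 equiv per 6), THF, −78 °C; 2 (1.0 equiv), −78 → 0 °C; Ph3BiF2 (1.5 equiv), −78 °C → rt; aq. NH4Cl
Reagents that add atoms: none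
Why: Enantiospecific sp2–sp3 boronate coupling of a para-lithiated phenoxide: Ph3BiF2 turns the phenoxide oxygen of 8 into a leaving group, so the para carbon becomes an acceptor and the sec-alkyl group undergoes a stereoretentive 1,2-metallate shift from boron to C4; fluoride then removes boron from 9 and the ring rearomatises, carrying C8 over unchanged (R in 2, R in 10).

**Step 5**
Reactants: 10 2-allyl-4-[(2R)-1-(3,4-dimethoxyphenyl)propan-2-yl]-5-methoxyphenol
Product: 11 (4R)-2-allyl-4-[(2R)-1-(3,4-dimethoxyphenyl)propan-2-yl]-4,5-dimethoxycyclohexa-2,5-dien-1-one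
Conditions: PhI(OAc)2 (1.1 equiv), MeOH, 0 °C; chromatographic removal of the C4 epimer
Reagents that add atoms: methanol, CO
Why: Hypervalent-iodine oxidative dearomatisation: two-electron oxidation of the phenol and capture by methanol at the para carbon gives the p-quinol methyl ether; C4 is set by 1,2-induction from C8 (with C8–H eclipsing the C5–OMe side, methanol enters anti to the 3,4-dimethoxybenzyl arm, which gives 4R), but this bias is expected to be modest, so the 4S epimer is removed by chromatography.

**Compound list**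
1 | (E)-methylisoeugenol, 1,2-dimethoxy-4-[(E)-prop-1-enyl]benzene | C/C=C/c1ccc(OC)c(OC)c1 | starting material
2 | (R)-2-[1-(3,4-dimethoxyphenyl)propan-2-yl]-4,4,5,5-tetramethyl-1,3,2-dioxaborolane | C[C@H](Cc1ccc(OC)c(OC)c1)B1OC(C)(C)C(C)(C)O1 | intermediate
3 | 4-bromo-3-methoxyphenol | COc1cc(O)ccc1Br | starting material
4 | 4-(allyloxy)-1-bromo-2-methoxybenzene | COc1cc(OCC=C)ccc1Br | intermediate
5 | 6-allyl-4-bromo-3-methoxycyclohexa-2,4-dien-1-one (racemic at C6) | C=CCC1C=C(Br)C(OC)=CC1=O | intermediate (not isolated)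
6 | 2-allyl-4-bromo-5-methoxyphenol | C=CCc1cc(Br)c(OC)cc1O | intermediate
7 | lithium 2-allyl-4-lithio-5-methoxyphenoxide | C=CCc1cc([Li])c(OC)cc1O[Li] | intermediate (not isolated)
8 | lithium (5-allyl-4-lithiooxy-2-methoxyphenyl)[(2R)-1-(3,4-dimethoxyphenyl)propan-2-yl](pinacolato)borate | C=CCc1cc([B-]2(OC(C)(C)C(C)(C)O2)[C@H](C)Cc2ccc(OC)c(OC)c2)c(OC)cc1O[Li].[Li+] | intermediate (not isolated)
9 | 2-allyl-4-[(2R)-1-(3,4-dimethoxyphenyl)propan-2-yl]-5-methoxy-4-(4,4,5,5-tetramethyl-1,3,2-dioxaborolan-2-yl)cyclohexa-2,5-dien-1-one (C4 not controlled; both epimers give 10) | C=CCC1=CC(B2OC(C)(C)C(C)(C)O2)([C@H](C)Cc2ccc(OC)c(OC)c2)C(OC)=CC1=O | intermediate (not isolated)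
10 | 2-allyl-4-[(2R)-1-(3,4-dimethoxyphenyl)propan-2-yl]-5-methoxyphenol | C=CCc1cc([C@H](C)Cc2ccc(OC)c(OC)c2)c(OC)cc1O | intermediate
11 | (4R)-2-allyl-4-[(2R)-1-(3,4-dimethoxyphenyl)propan-2-yl]-4,5-dimethoxycyclohexa-2,5-dien-1-one | C=CCC1=C[C@](OC)([C@H](C)Cc2ccc(OC)c(OC)c2)C(OC)=CC1=O | target

**Totals**
Total step count: 5. Longest linear sequence: 4 steps (3 → 4 → 6 → 10 → 11).

**Steps most likely to fail**

Step 4 (key coupling). The boronate complex must form next to the 5-OMe group, and the shift must deliver a secondary alkyl group to a hindered carbon. The fallback sets out from 2 and 6 and comes back at 10. Treat 2 with KHF2 (MeOH/H2O) to give potassium (R)-[1-(3,4-dimethoxyphenyl)propan-2-yl]trifluoroborate F1. Silylate 6 (TBSCl, imidazole, DMF) to (2-allyl-4-bromo-5-methoxyphenoxy)(tert-butyl)dimethylsilane F2. Join F1 and F2 by a stereoretentive Pd-catalysed secondary-alkyl Suzuki–Miyaura coupling (Pd precatalyst with a retention-selective biarylphosphine, K2CO3, toluene/H2O, 100 °C) to tert-butyl{2-allyl-4-[(2R)-1-(3,4-dimethoxyphenyl)propan-2-yl]-5-methoxyphenoxy}dimethylsilane F3. Cleave the silyl ether with TBAF (THF, 0 °C) to reach 10.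

Step 5 (C4 configuration). Facial selectivity of methanol capture rests only on the neighbouring C8 centre and may be near 1:1. The fallback sets out from 10 and comes back at 11. Oxidise 10 with PhI(OCOCF3)2 in MeCN/H2O at 0 °C to the p-quinol (4R)-2-allyl-4-[(2R)-1-(3,4-dimethoxyphenyl)propan-2-yl]-4-hydroxy-5-methoxycyclohexa-2,5-dien-1-one F4. Separate the C4 epimers at this stage, where the free tertiary alcohols differ more in polarity and crystallinity. Then O-methylate F4 (MeI, Ag2O, CaSO4, rt) to 11.

Step 3 (Claisen regiochemistry). Migration to the carbon between the two oxygens would give the wrong allyl isomer. The fallback sets out from 3 and comes back at 6 without a new compound. Form the sodium phenoxide of 3 (NaH, toluene) and heat with allyl bromide (80–110 °C). Ion-pair C-allylation then takes the less hindered ortho carbon, passing through the same dienone 5 to 6. Any O-allyl ether 4 formed alongside is sent through step 3.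

**Further compounds**
F1 | step 4 | potassium (R)-[1-(3,4-dimethoxyphenyl)propan-2-yl]trifluoroborate | C[C@H](Cc1ccc(OC)c(OC)c1)[B-](F)(F)F.[K+]
F2 | step 4 | (2-allyl-4-bromo-5-methoxyphenoxy)(tert-butyl)dimethylsilane | C=CCc1cc(Br)c(OC)cc1O[Si](C)(C)C(C)(C)C
F3 | step 4 | tert-butyl{2-allyl-4-[(2R)-1-(3,4-dimethoxyphenyl)propan-2-yl]-5-methoxyphenoxy}dimethylsilane | C=CCc1cc([C@H](C)Cc2ccc(OC)c(OC)c2)c(OC)cc1O[Si](C)(C)C(C)(C)C
F4 | step 5 | (4R)-2-allyl-4-[(2R)-1-(3,4-dimethoxyphenyl)propan-2-yl]-4-hydroxy-5-methoxycyclohexa-2,5-dien-1-one | C=CCC1=C[C@](O)([C@H](C)Cc2ccc(OC)c(OC)c2)C(OC)=CC1=O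
F0 | step 3 | none | none
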